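**Plan** (labdane numbering is used for all intermediates)

- Retrosynthesis: cut the O19–acyl bond of the coumarate, then C12–C13 (diene arm), then C8–C9 (ring B), then C6=C7 and C9=C11 (two Wittig-made arms), and last ring A at C1–C10 and C4–C5 together with the O19–C6 ester link.
- Forward: a (Z)-2-methylpentadienol and (E)-3-formylcrotonic acid are joined as an ester; an intramolecular Diels–Alder reaction closes ring A and a temporary γ-lactone; the lactone carbon and the formyl carbon are each extended by a Wittig reaction; ring B is closed by an intramolecular allylchromium addition to the C8 ketone; a B-alkyl Suzuki coupling adds C13–C16; acylation of O19 ends the route.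
- Enabling feature: the oxygen on C19 hangs from C4, next to C5, so an ester from O19 to a carboxyl carbon C6 on C5 ties the diene C1–C4 to the dienophile C5=C10 through three atoms; that lactone is opened later and its carbonyl carbon becomes C6 of ring B.
- Stereochemistry: C4 from the Z diene (only a cis-fused lactone can form), the trans 5-H/10-CH3 relation from the E dienophile, the absolute configuration from a chiral oxazaborolidinium catalyst; C8 and C9 from a chair transition state of the allylchromium addition, relayed from C10.

Key step: step 7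

Assumption: the oxazaborolidinium made from (R)-α,α-diphenylprolinol is taken to expose the enal face that leads to 10; if the facial sense is the opposite, the catalyst from (S)-α,α-diphenylprolinol is used instead.

**Step 1**
Reactants: 1 acrolein; 2 ethyl 2-[bis(2,2,2-trifluoroethoxy)phosphoryl]propanoate
Product: 3 ethyl (2Z)-2-methylpenta-2,4-dienoate
Conditions: KN(SiMe3)2, 18-crown-6, THF, −78 °C
Reagents that add atoms: none
Why: Still–Gennari variant of the Horner–Wadsworth–Emmons olefination, in which the electron-poor trifluoroethyl phosphonate eliminates under kinetic control and should give the Z trisubstituted enoate that later puts C19 on the inside position of the diene terminus C4.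

**Step 2**
Reactants: 3 ethyl (2Z)-2-methylpenta-2,4-dienoate
Product: 4 (2Z)-2-methylpenta-2,4-dien-1-ol
Conditions: i-Bu2AlH (2.2 equiv), CH2Cl2, −78 °C; aq. potassium sodium tartrate
Reagents that add atoms: none
Why: 1,2-reduction of a conjugated ester by the aluminium hydride should give the allylic alcohol without touching the diene or its Z geometry.

**Step 3**
Reactants: 5 ethyl (2E)-3-methyl-4-oxobut-2-enoate
Product: 6 ethyl (2E)-4,4-diethoxy-3-methylbut-2-enoate
Conditions: HC(OEt)3, EtOH, p-TsOH (cat.), rt
Reagents that add atoms: triethyl orthoformate, CCOC(OCC)OCC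
Why: acid-catalysed acetalisation with the orthoformate as water scavenger masks the formyl group so that the ester can be saponified, and the E geometry of the commercial enal is kept.

**Step 4**
Reactants: 6 ethyl (2E)-4,4-diethoxy-3-methylbut-2-enoate
Product: 7 (2E)-4,4-diethoxy-3-methylbut-2-enoic acid
Conditions: LiOH, THF/H2O, rt; then cold 1 M HCl to pH 4
Reagents that add atoms: lithium hydroxide, [Li+].[OH-]
Why: saponification of the ethyl ester proceeds by acyl substitution while the acetal is inert to base and survives the brief, cold, weakly acidic work-up.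

**Step 5**
Reactants: 4 (2Z)-2-methylpenta-2,4-dien-1-ol; 7 (2E)-4,4-diethoxy-3-methylbut-2-enoic acid
Product: 8 (2Z)-2-methylpenta-2,4-dien-1-yl (2E)-4,4-diethoxy-3-methylbut-2-enoate
Conditions: DCC, DMAP (cat.), CH2Cl2, 0 °C → rt
Reagents that add atoms: none
Why: Steglich esterification joins the two fragments under neutral conditions, so the Z diene and the E enoate should both be preserved.

**Step 6**
Reactants: 8 (2Z)-2-methylpenta-2,4-dien-1-yl (2E)-4,4-diethoxy-3-methylbut-2-enoate
Product: 9 (2Z)-2-methylpenta-2,4-dien-1-yl (2E)-3-methyl-4-oxobut-2-enoate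
Conditions: PPTS (cat.), acetone/H2O (9:1), 45 °C
Reagents that add atoms: water, O
Why: mild acid-catalysed acetal hydrolysis should unmask the enal without cleaving the dienyl ester.

**Step 7**
Reactants: 9 (2Z)-2-methylpenta-2,4-dien-1-yl (2E)-3-methyl-4-oxobut-2-enoate
Product: 10 (3aS,7S,7aS)-3a,7-dimethyl-1-oxo-1,3,3a,6,7,7a-hexahydro-2-benzofuran-7-carbaldehyde (ring A with C2=C3; on C4 18-CH3 α and the lactone 19-CH2O β; 5-H α with lactone carbonyl C6; on C10 20-CH3 β and the formyl carbon C9)
Conditions: (R)-B-(o-tolyl)oxazaborolidine from (R)-α,α-diphenylprolinol (20 mol %), HNTf2 (18 mol %), BHT, CH2Cl2 (0.02 M), −40 → −20 °C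
Reagents that add atoms: none
Why: Proposed new method: coordination of the formyl oxygen of 9 to the boron of the chiral oxazaborolidinium cation lowers the LUMO of the C5=C10 double bond, and the tethered Z diene C1=C2–C3=C4 adds across it in a concerted, asynchronous [4+2] cycloaddition in which the internal C4–C5 bond leads and the C1–C10 bond completes ring A; the closest known reaction types are the oxazaborolidinium-catalysed Diels–Alder reaction of 2-substituted enals and the thermal intramolecular Diels–Alder reaction of ester-linked 1,3,8-nonatrienes, which have not been combined on an ester-tethered triene. Ring A (six-membered carbocycle) closes in the [4+2] mode, and the temporary five-membered lactone closes through the three-atom tether C19–O–C6 that joins C4 to C5. C4 is controlled by the Z geometry of the diene, because a tether on the inside position of the diene terminus can reach C5 only with a cis ring fusion (C19 and C6 both β), and the trans relation of 5-H and 10-CH3 follows from suprafacial addition to the E dienophile (C6 and C20 cis on the alkene), with the formyl group endo. The absolute configuration at C4, C5 and C10 comes from the catalyst, which shields one face of the bound enal. The step needs enantiofacial selectivity and suppression of the [1,5]-hydrogen shift of the Z diene; the first rests on the formyl group as the single strongly basic binding site, the second on the low temperature that Lewis acid activation allows.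

**Step 8**
Reactants: 10 bicyclic lactone aldehyde
Product: 11 (3aS,7S,7aS)-3a,7-dimethyl-1-oxooctahydro-2-benzofuran-7-carbaldehyde (10 with C2–C3 saturated)
Conditions: H2 (1 atm), Pd/C (10 %), EtOAc, rt
Reagents that add atoms: none
Why: heterogeneous hydrogenation of the cis-disubstituted ring alkene, the only C=C present, should leave the neopentyl aldehyde and the lactone untouched and creates no stereocenter.

**Step 9**
Reactants: 11 saturated lactone aldehyde; 12 ethyl (triphenylphosphoranylidene)acetate
Product: 13 lactone enoate (11 with the formyl group replaced by (E)-CH=CH–CO2Et, C9=C11 with C12 as ester carbon)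
Conditions: toluene, 90 °C
Reagents that add atoms: none
Why: Wittig olefination with a stabilised ylide should give the E enoate under neutral conditions that spare the lactone and the C5 stereocenter next to it.

**Step 10**
Reactants: 13 lactone enoate
Product: 14 lactol allylic alcohol (C6 as cyclic hemiacetal to O19, anomer mixture; C10 arm (E)-CH=CH–CH2OH)
Conditions: i-Bu2AlH (3.5 equiv), CH2Cl2, −78 °C; aq. potassium sodium tartrate
Reagents that add atoms: none
Why: at −78 °C the aluminium hydride reduces the lactone only as far as the stable tetrahedral aluminate (lactol after work-up) and reduces the enoate 1,2 to the allylic alcohol, so both carbonyl groups are set to the needed level in one operation.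

**Step 11**
Reactants: 14 lactol allylic alcohol; 15 1-(triphenylphosphoranylidene)propan-2-one
Product: 16 hydroxy enone (ring A cyclohexane; C4: 18-CH3 α, 19-CH2OH β; C5: H α and the arm (E)-CH=CH–C(=O)CH3 = C6=C7–C8–C17; C10: 20-CH3 β and the arm (E)-CH=CH–CH2OH = C9=C11–C12)
Conditions: toluene, 90 °C; crude product taken on at once
Reagents that add atoms: none
Why: Wittig olefination of the ring-opened hydroxy aldehyde tautomer of the lactol with a stabilised ylide should give the E enone, adding C7, C8 and C17 and freeing O19, under neutral conditions that do not epimerise C5.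

**Step 12**
Reactants: 16 hydroxy enone
Product: 17 keto diol (16 with C6–C7 saturated: C5 arm CH2CH2C(=O)CH3)
Conditions: [(Ph3P)CuH]6 (0.5 equiv), degassed toluene, H2O (trace), rt
Reagents that add atoms: none
Why: conjugate reduction by the phosphine-stabilised copper hydride is selective for the enone and should leave the isolated allylic-alcohol alkene C9=C11 and both hydroxyls untouched.

**Step 13**
Reactants: 17 keto diol
Product: 18 allylic chloride (17 with 12-OH replaced by Cl)
Conditions: NCS, Me2S, CH2Cl2, −20 → 0 °C
Reagents that add atoms: N-chlorosuccinimide, O=C1CCC(=O)N1Cl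
Why: Corey–Kim chlorination, in which the allylic alkoxysulfonium ion collapses by chloride substitution while the neopentyl C19 alkoxysulfonium ion cannot be displaced and returns the alcohol on work-up.

**Step 14**
Reactants: 18 allylic chloride
Product: 20 13,14,15,16-tetranorlabd-11-ene-8α,19-diol, via allylchromium dichloride 19 (not isolated)
Conditions: CrCl2 (6 equiv), LiI (cat.), THF/DMF, rt, 0.005 M; aq. NH4Cl
Reagents that add atoms: none
Why: intramolecular Nozaki–Hiyama allylation, in which divalent chromium converts the chloride into the (E)-allylchromium species 19 that adds through its γ-carbon C9 to the C8 ketone in a six-membered chair transition state fused to the forming chair of ring B; with C10 equatorial on that chair the oxygen lies anti to C10 and becomes the equatorial 8α-hydroxyl (C17 axial, β), and with the ring arm C7 equatorial the vinyl group becomes equatorial (9β, 9-H α).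

**Step 15**
Reactants: 20 13,14,15,16-tetranorlabd-11-ene-8α,19-diol; 21 chloroprene (2-chlorobuta-1,3-diene)
Product: 23 labda-13(16),14-diene-8α,19-diol, via B-alkyl-9-BBN adduct 22 (not isolated)
Conditions: 9-borabicyclo[3.3.1]nonane (3.5 equiv), THF, 0 → 60 °C; then 21 (5 equiv), Pd(OAc)2 (5 mol %), SPhos (10 mol %), aq. K3PO4, BHT, THF, 60 °C, sealed tube
Reagents that add atoms: none
Why: anti-Markovnikov hydroboration of the vinyl group followed by B-alkyl Suzuki–Miyaura coupling with the alkenyl chloride on zerovalent palladium forms C12–C13 and the 2-substituted butadiene without ever placing a leaving group on C12, so the free 8-hydroxyl cannot close to the 8,12-ether.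

**Step 16**
Reactants: 23 labda-13(16),14-diene-8α,19-diol; 24 (2E)-3-(4-acetoxyphenyl)prop-2-enoic acid
Product: 26 8α-hydroxylabda-13(16),14-dien-19-yl (E)-4-acetoxycinnamate, via mixed anhydride 25 (not isolated)
Conditions: 24, 2,4,6-trichlorobenzoyl chloride, Et3N, toluene, rt; then 23, DMAP, toluene, rt → 40 °C
Reagents that add atoms: none
Why: Yamaguchi esterification, in which the mixed anhydride 25 acylates the primary neopentyl O19 through the acylpyridinium ion while the tertiary 8-hydroxyl is too hindered to react.

**Step 17**
Reactants: 26 8α-hydroxylabda-13(16),14-dien-19-yl (E)-4-acetoxycinnamate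
Product: 27 8α-hydroxylabda-13(16),14-dien-19-yl p-hydroxycinnamate (target)
Conditions: NH4OAc, MeOH/H2O (4:1), rt
Reagents that add atoms: none
Why: mild methanolysis cleaves the aryl acetate, whose phenoxide is a far better leaving group, and should spare the hindered alkyl cinnamate, the diene and the tertiary alcohol.

**Compound list**

1 | acrolein (prop-2-enal) | C=CC=O | starting material
2 | ethyl 2-[bis(2,2,2-trifluoroethoxy)phosphoryl]propanoate | CCOC(=O)C(C)P(=O)(OCC(F)(F)F)OCC(F)(F)F | starting material
3 | ethyl (2Z)-2-methylpenta-2,4-dienoate | C=C/C=C(/C)C(=O)OCC | intermediate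
4 | (2Z)-2-methylpenta-2,4-dien-1-ol | C=C/C=C(/C)CO | intermediate
5 | ethyl (2E)-3-methyl-4-oxobut-2-enoate | CCOC(=O)/C=C(\C)C=O | starting material
6 | ethyl (2E)-4,4-diethoxy-3-methylbut-2-enoate | CCOC(=O)/C=C(\C)C(OCC)OCC | intermediate
7 | (2E)-4,4-diethoxy-3-methylbut-2-enoic acid | OC(=O)/C=C(\C)C(OCC)OCC | intermediate
8 | (2Z)-2-methylpenta-2,4-dien-1-yl (2E)-4,4-diethoxy-3-methylbut-2-enoate | C=C/C=C(/C)COC(=O)/C=C(\C)C(OCC)OCC | intermediate
9 | (2Z)-2-methylpenta-2,4-dien-1-yl (2E)-3-methyl-4-oxobut-2-enoate | C=C/C=C(/C)COC(=O)/C=C(\C)C=O | intermediate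
10 | (3aS,7S,7aS)-3a,7-dimethyl-1-oxo-1,3,3a,6,7,7a-hexahydro-2-benzofuran-7-carbaldehyde (cis-fused lactone aldehyde; 19-CH2O β, 18-CH3 α, 5-H α, 20-CH3 β) | O=C[C@@]1(C)CC=C[C@]2(C)COC(=O)[C@H]12 | intermediate
11 | (3aS,7S,7aS)-3a,7-dimethyl-1-oxooctahydro-2-benzofuran-7-carbaldehyde | O=C[C@@]1(C)CCC[C@]2(C)COC(=O)[C@H]12 | intermediate
12 | ethyl (triphenylphosphoranylidene)acetate | CCOC(=O)C=P(c1ccccc1)(c1ccccc1)c1ccccc1 | starting material
13 | lactone enoate: 11 with CHO replaced by (E)-CH=CH–CO2Et (C9=C11, C12) | CCOC(=O)/C=C/[C@@]1(C)CCC[C@]2(C)COC(=O)[C@H]12 | intermediate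
14 | lactol allylic alcohol: cyclic hemiacetal at C6 to O19; C10 arm (E)-CH=CH–CH2OH | OC/C=C/[C@@]1(C)CCC[C@]2(C)COC(O)[C@H]12 | intermediate
15 | 1-(triphenylphosphoranylidene)propan-2-one | CC(=O)C=P(c1ccccc1)(c1ccccc1)c1ccccc1 | starting material
16 | hydroxy enone: ring A with 19-CH2OH β and 18-CH3 α on C4, (E)-4-oxopent-1-enyl on C5 (5-H α), 20-CH3 β and (E)-3-hydroxyprop-1-enyl on C10 | CC(=O)/C=C/[C@H]1[C@@](C)(CO)CCC[C@]1(C)/C=C/CO | intermediate
17 | keto diol: 16 with the C5 arm saturated (3-oxobutyl) | CC(=O)CC[C@H]1[C@@](C)(CO)CCC[C@]1(C)/C=C/CO | intermediate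
18 | allylic chloride: 17 with 12-OH replaced by Cl | CC(=O)CC[C@H]1[C@@](C)(CO)CCC[C@]1(C)/C=C/CCl | intermediate
19 | allylchromium dichloride from 18 (C12–CrCl2) | CC(=O)CC[C@H]1[C@@](C)(CO)CCC[C@]1(C)/C=C/C[Cr](Cl)Cl | intermediate (not isolated)
20 | 13,14,15,16-tetranorlabd-11-ene-8α,19-diol | C=C[C@@H]1[C@@]2(C)CCC[C@](C)(CO)[C@@H]2CC[C@@]1(C)O | intermediate
21 | chloroprene (2-chlorobuta-1,3-diene) | C=CC(Cl)=C | starting material
22 | B-(8α,19-dihydroxy-13,14,15,16-tetranorlabdan-12-yl)-9-borabicyclo[3.3.1]nonane (drawn with free hydroxyls) | B1(CC[C@@H]3[C@@]4(C)CCC[C@](C)(CO)[C@@H]4CC[C@@]3(C)O)C2CCCC1CCC2 | intermediate (not isolated)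
23 | labda-13(16),14-diene-8α,19-diol | C=CC(=C)CC[C@@H]1[C@@]2(C)CCC[C@](C)(CO)[C@@H]2CC[C@@]1(C)O | intermediate
24 | (2E)-3-(4-acetoxyphenyl)prop-2-enoic acid | CC(=O)Oc1ccc(/C=C/C(=O)O)cc1 | starting material
25 | (E)-4-acetoxycinnamic 2,4,6-trichlorobenzoic anhydride | CC(=O)Oc1ccc(/C=C/C(=O)OC(=O)c2c(Cl)cc(Cl)cc2Cl)cc1 | intermediate (not isolated)
26 | 8α-hydroxylabda-13(16),14-dien-19-yl (E)-4-acetoxycinnamate | C=CC(=C)CC[C@@H]1[C@@]2(C)CCC[C@](C)(COC(=O)/C=C/c3ccc(OC(C)=O)cc3)[C@@H]2CC[C@@]1(C)O | intermediate
27 | 8α-hydroxylabda-13(16),14-dien-19-yl p-hydroxycinnamate | C=CC(=C)CC[C@@H]1[C@@]2(C)CCC[C@](C)(COC(=O)/C=C/c3ccc(O)cc3)[C@@H]2CC[C@@]1(C)O | target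

**Step count**

Total: 17 steps. Longest linear sequence: 15 steps (steps 1, 2 and 5–17; steps 3 and 4 form the side branch).

**Steps most likely to fail**

1. Step 7 (labelled step). What may go wrong: poor enantiofacial control if the catalyst binds the ester carbonyl as well as the formyl group; ionisation of the dienyl ester by the Lewis acid; and slow cycloaddition of the Z diene, which allows polymerisation. Fallback, from 9 back to 10, by known chemistry: heating 9 in toluene with BHT at 120 °C in a sealed tube should bring about the uncatalysed cycloaddition of the ester-linked nonatriene and give 10 together with its mirror image, ent-10 F1. Condensation of this mixture with (1R,2R)-N,N'-dimethyl-1,2-diphenylethane-1,2-diamine (4 Å sieves, CH2Cl2) gives two diastereomeric imidazolidines, the aminal of 10 F2 and the aminal of ent-10 F3, to be separated by chromatography. Hydrolysis of F2 (0.5 M HCl, Et2O/H2O, 0 °C) returns enantiopure 10 and the diamine.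

2. Step 14. What may go wrong: loss of stereocontrol at C8 and C9 if the closed chair transition state is abandoned to escape the 1,3-diaxial C17/C20 interaction; protonation of the allylchromium species before it adds; intermolecular coupling. Fallback, from 17 back to 20, with the polarity at C8 reversed: acetylation of both hydroxyls of 17 (Ac2O, pyridine, DMAP) gives the keto diacetate F4. SmI2 (THF, HMPA, t-BuOH, −78 → 0 °C) reduces the ketone to a ketyl radical that adds 6-exo to C9, and the organosamarium formed on further reduction expels the allylic acetate to leave the vinyl group, giving the 19-acetate of 20 F5, with the oxygen expected anti to the acceptor arm. K2CO3 in MeOH then removes the acetate and gives 20.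

3. Step 11. What may go wrong: slow olefination of the hindered lactol; oxa-Michael addition of the freed 19-hydroxyl to C6 of the new enone, which would lock C6 as an ether carbon; epimerisation at C5 through the open aldehyde. Fallback, from 14 back to 17, with no enone at any stage: Wittig reaction of 14 with methoxymethylenetriphenylphosphorane (from the phosphonium chloride and KN(SiMe3)2, THF) gives the methyl enol ether F6. Hydrolysis (1 M HCl, THF, 0 °C) gives the C7 aldehyde, held as its six-membered lactol with O19, the δ-lactol F7. A second Wittig reaction with (1-methoxyethylidene)triphenylphosphorane gives the 2-methoxypropenyl compound F8. Hydrolysis (oxalic acid, wet THF) gives the methyl ketone 17, so that step 12 is not needed.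

**Further compounds**

F1 | step 7 | ent-10, (3aR,7R,7aR)-3a,7-dimethyl-1-oxo-1,3,3a,6,7,7a-hexahydro-2-benzofuran-7-carbaldehyde | O=C[C@]1(C)CC=C[C@@]2(C)COC(=O)[C@@H]12
F2 | step 7 | aminal of 10 with (1R,2R)-N,N'-dimethyl-1,2-diphenylethane-1,2-diamine | CN1[C@H](c2ccccc2)[C@@H](c2ccccc2)N(C)C1[C@@]1(C)CC=C[C@]2(C)COC(=O)[C@H]12
F3 | step 7 | aminal of ent-10 with (1R,2R)-N,N'-dimethyl-1,2-diphenylethane-1,2-diamine | CN1[C@H](c2ccccc2)[C@@H](c2ccccc2)N(C)C1[C@]1(C)CC=C[C@@]2(C)COC(=O)[C@@H]12
F4 | step 14 | keto diacetate (12,19-di-O-acetyl-17) | CC(=O)CC[C@H]1[C@@](C)(COC(C)=O)CCC[C@]1(C)/C=C/COC(C)=O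
F5 | step 14 | 8α-hydroxy-13,14,15,16-tetranorlabd-11-en-19-yl acetate | C=C[C@@H]1[C@@]2(C)CCC[C@](C)(COC(C)=O)[C@@H]2CC[C@@]1(C)O
F6 | step 11 | methyl enol ether (C5 arm CH=CH–OCH3, E/Z mixture) | COC=C[C@H]1[C@@](C)(CO)CCC[C@]1(C)/C=C/CO
F7 | step 11 | δ-lactol (C7 hemiacetal to O19, anomer mixture) | OC1C[C@H]2[C@@](C)(CO1)CCC[C@]2(C)/C=C/CO
F8 | step 11 | 2-methoxypropenyl compound (C5 arm CH2–CH=C(OCH3)CH3, E/Z mixture) | COC(C)=CC[C@H]1[C@@](C)(CO)CCC[C@]1(C)/C=C/CO
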